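Rings A and B of this cis-fused eudesmane share the C5–C10 bond. The C8 ketone can be read as a masked 2-silyloxydiene C10=C9–C8=C7. The oxygenated C4 can be read as a former ketone that activates a C5=C6 vinyl group. A single intramolecular Diels–Alder reaction of an open-chain trienone therefore makes C5–C10 and C6–C7, closes both rings, and sets C5, quaternary C10 and C7. The precursor is an (R)-4-benzyloxy-9-silyloxy-7,11-dimethyl-(7E,9Z)-dodeca-1,7,9-trien-3-one. Its α-benzyloxy ketone is locked as a magnesium chelate, so that C3 selects the diene face. Afterwards C4 is methylated from the convex face, C7 is equilibrated, and O4 and O3 are acylated.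

Key step: step 10

Remark: eudesmane numbering (C1–C15) is used for all intermediates, cyclopentadienyl ligands are drawn η1 in SMILES, and the carbinol centre of the C7–C10 fragment is carried as a racemate because it is oxidised away.

Step 1
Reactants: 1 (R)-3-hydroxydihydrofuran-2(3H)-one
Product: 2 (R)-3-(benzyloxy)dihydrofuran-2(3H)-one
Conditions: BnBr, Ag2O, 4 Å MS, CH2Cl2, rt, dark
Reagents that add atoms: benzyl bromide BrCc1ccccc1
Why: Silver-oxide-promoted Williamson-type O-benzylation runs under essentially neutral conditions, so the lactone stays closed and the C3 stereocentre next to the carbonyl is not enolised.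

Step 2
Reactants: 2 (R)-3-(benzyloxy)dihydrofuran-2(3H)-one
Product: 3 (R)-2-(benzyloxy)-4-hydroxy-N-methoxy-N-methylbutanamide
Conditions: MeNH(OMe)·HCl, AlMe3, CH2Cl2, 0 °C to rt
Reagents that add atoms: N,O-dimethylhydroxylamine hydrochloride CNOC.Cl
Why: Weinreb aminolysis of a lactone with the aluminium amide made in the flask attacks only the acyl carbon C4, which frees the C1 hydroxyl and leaves C3 untouched.

Step 3
Reactants: 3 (R)-2-(benzyloxy)-4-hydroxy-N-methoxy-N-methylbutanamide
Product: 4 (R)-2-(benzyloxy)-4-iodo-N-methoxy-N-methylbutanamide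
Conditions: I2, PPh3, imidazole, CH2Cl2, 0 °C
Reagents that add atoms: iodine II
Why: Appel-type iodination replaces the activated primary hydroxyl by SN2 attack of iodide at C1, which at 0 °C should outrun relactonisation.

Step 4
Reactants: 5 3-methylbutanal
Product: 6 (±)-6-methylhept-2-yn-4-ol
Conditions: CH3C≡CMgBr, THF, 0 °C; aq. quench
Reagents that add atoms: 1-propynylmagnesium bromide CC#C[Mg]Br
Why: 1,2-Addition of an alkynyl Grignard reagent to an unhindered aldehyde is routine, and the new carbinol centre needs no control because step 6 oxidises it.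

Step 5
Reactants: 6 (±)-6-methylhept-2-yn-4-ol
Product: 8 (±)-(E)-2-iodo-6-methylhept-2-en-4-ol, via alkenylzirconocene 7 (not isolated)
Conditions: Cp2Zr(H)Cl (2.3 equiv), THF, rt, dark; then I2, 0 °C
Reagents that add atoms: iodine II
Why: Hydrozirconation with the Schwartz reagent adds Zr–H syn with zirconium on the less hindered, methyl-bearing carbon (the first equivalent only deprotonates the hydroxyl), and iodinolysis with retention fixes the E geometry that becomes C10=C9.

Step 6
Reactants: 8 (±)-(E)-2-iodo-6-methylhept-2-en-4-ol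
Product: 9 (E)-2-iodo-6-methylhept-2-en-4-one
Conditions: MnO2 (activated), CH2Cl2, rt, dark
Reagents that add atoms: none
Why: MnO2 oxidation of an allylic alcohol is neutral and heterogeneous, so the vinyl iodide should keep its geometry.

Step 7
Reactants: 4 (R)-2-(benzyloxy)-4-iodo-N-methoxy-N-methylbutanamide; 9 (E)-2-iodo-6-methylhept-2-en-4-one
Product: 11 (R,E)-2-(benzyloxy)-N-methoxy-N,5,9-trimethyl-7-oxodec-5-enamide, via alkylzinc iodide 10 (not isolated)
Conditions: Zn dust, LiCl, THF, 25–35 °C; then 9, PdCl2(dppf) (3 mol %), THF, 0 °C to rt, dark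
Reagents that add atoms: none
Why: LiCl-assisted zinc insertion tolerates the Weinreb amide, and the Negishi sp3–sp2 coupling replaces the vinylic iodide with retention, so the tether ends up trans to C8 and the C14 methyl cis to it.

Step 8
Reactants: 11 (R,E)-2-(benzyloxy)-N-methoxy-N,5,9-trimethyl-7-oxodec-5-enamide
Product: 13 (R,5E,7Z)-2-(benzyloxy)-7-((tert-butyldimethylsilyl)oxy)-N-methoxy-N,5,9-trimethyldeca-5,7-dienamide, via potassium dienolate 12 (not isolated)
Conditions: KN(SiMe3)2 (1.05 equiv), THF, −78 °C; then TBSCl, −78 to 0 °C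
Reagents that add atoms: tert-butyldimethylsilyl chloride CC(C)(C)[Si](C)(C)Cl
Why: Kinetic α′-deprotonation of the enone at C7 gives the cross-conjugated dienolate, its Z(O) geometry is favoured because the alternative pushes the isopropyl group against the bulky alkenyl residue, and O-silylation traps it without touching the far less acidic amide α-proton.

Step 9
Reactants: 13 (R,5E,7Z)-2-(benzyloxy)-7-((tert-butyldimethylsilyl)oxy)-N-methoxy-N,5,9-trimethyldeca-5,7-dienamide
Product: 14 (R,7E,9Z)-4-(benzyloxy)-9-((tert-butyldimethylsilyl)oxy)-7,11-dimethyldodeca-1,7,9-trien-3-one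
Conditions: CH2=CHMgBr, THF, −78 to −20 °C; inverse quench into cold aq. citric acid/Et2O; used at once
Reagents that add atoms: vinylmagnesium bromide C=C[Mg]Br
Why: In the Weinreb ketone synthesis the chelated tetrahedral adduct stops the addition at the ketone stage, the silyl dienol ether is inert to the Grignard reagent, and the cold acidic inverse quench protonates the liberated amine before it can add to the new enone.

Step 10
Reactants: 14 (R,7E,9Z)-4-(benzyloxy)-9-((tert-butyldimethylsilyl)oxy)-7,11-dimethyldodeca-1,7,9-trien-3-one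
Product: 15 (2R,4aR,7S,8aS)-2-(benzyloxy)-6-((tert-butyldimethylsilyl)oxy)-7-isopropyl-4a-methyl-3,4,4a,7,8,8a-hexahydronaphthalen-1(2H)-one
Conditions: MgBr2·OEt2 (2 equiv), 2,6-di-tert-butylpyridine (0.2 equiv), CH2Cl2 (0.005 M), −78 to 0 °C
Reagents that add atoms: none
Why: This is a concerted but asynchronous normal-demand [4+2] cycloaddition in which the nucleophilic enol-ether terminus C7 bonds early to the enone β-carbon C6 and the hindered C10–C5 bond follows late, which is what lets the quaternary centre form; the closest known reactions are Lewis-acid-promoted type 1 intramolecular Diels–Alder reactions of 1,7,9-decatrien-3-ones and cycloadditions of 4,4-disubstituted 2-silyloxydienes. Ring B (C5–C10) closes as the new cyclohexene of the cycloaddition, suprafacial on both partners, and ring A (C10, C1–C5) closes as the fused ring spanned by the four-atom tether in a chair-like array. C5 and C10 become cis because the tether carbonyl C4 lies endo under the diene, a preference that coordination of the Lewis acid should strengthen. The absolute sense at C5/C10 comes from C3, because the five-membered O3–Mg–O4 chelate holds the C3–O bond in the carbonyl plane (pseudo-equatorial on the forming chair), whereas an unchelated α-alkoxy group would have little equatorial bias, so only one diene face can be reached. C7 follows from the Z enol ether geometry, whose outside isopropyl group ends up cis to C1 and C4 (7-epi, corrected in step 12). Regiochemistry is fixed by the tether and is electronically matched, the C8 silyloxy group disfavours the s-trans rotamer through its clash with the inside C14 methyl, and high dilution suppresses intermolecular Mukaiyama–Michael addition.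

Step 11
Reactants: 15 (2R,4aR,7S,8aS)-2-(benzyloxy)-6-((tert-butyldimethylsilyl)oxy)-7-isopropyl-4a-methyl-3,4,4a,7,8,8a-hexahydronaphthalen-1(2H)-one
Product: 17 (1S,2R,4aR,7S,8aS)-2-(benzyloxy)-6-((tert-butyldimethylsilyl)oxy)-7-isopropyl-1,4a-dimethyl-1,2,3,4,4a,7,8,8a-octahydronaphthalen-1-yl acetate, via bromomagnesium alkoxide 16 (not isolated)
Conditions: MeMgBr, Et2O/CH2Cl2, −78 °C; then Ac2O, DMAP (cat.), −78 °C to rt
Reagents that add atoms: methylmagnesium bromide C[Mg]Br; acetic anhydride CC(=O)OC(C)=O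
Why: In this chelation-assisted Grignard 1,2-addition ring A stays in the chair with equatorial OBn, the concave α trajectory is blocked by axial C9, so methyl enters from the convex β face, and the axial alkoxide is acetylated in the same flask while C8 is still masked as its silyl enol ether.

Step 12
Reactants: 17 (1S,2R,4aR,7S,8aS)-2-(benzyloxy)-6-((tert-butyldimethylsilyl)oxy)-7-isopropyl-1,4a-dimethyl-1,2,3,4,4a,7,8,8a-octahydronaphthalen-1-yl acetate
Product: 19 (1S,2R,4aR,7R,8aS)-2-(benzyloxy)-7-isopropyl-1,4a-dimethyl-6-oxodecahydronaphthalen-1-yl acetate, via 7-epi ketone 18 (not isolated)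
Conditions: Bu4NF, AcOH, THF, 0 °C; then DBU, rt
Reagents that add atoms: none
Why: Fluoride cleavage of the silyl enol ether releases the C8 ketone, and amidine-base enolisation then equilibrates C7 to the equatorial isopropyl isomer, because the 7-epimer must place that group axial and syn to C4 or flip into a conformer with 1,3-diaxial C14 and C15 methyls.

Step 13
Reactants: 19 (1S,2R,4aR,7R,8aS)-2-(benzyloxy)-7-isopropyl-1,4a-dimethyl-6-oxodecahydronaphthalen-1-yl acetate
Product: 20 (1S,2R,4aR,7R,8aS)-2-hydroxy-7-isopropyl-1,4a-dimethyl-6-oxodecahydronaphthalen-1-yl acetate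
Conditions: H2 (1 atm), Pd/C, EtOAc, rt
Reagents that add atoms: none
Why: Catalytic hydrogenolysis cleaves only the benzyl ether, and its neutral medium should keep the neighbouring tertiary acetate from migrating.

Step 14
Reactants: 21 angelic acid, (Z)-2-methylbut-2-enoic acid
Product: 22 (Z)-2-methylbut-2-en-1-ol
Conditions: LiAlH4, Et2O, 0 °C to rt
Reagents that add atoms: none
Why: Hydride reduction of the carboxylic acid proceeds by 1,2-attack and leaves the trisubstituted alkene alone, so the Z geometry is kept.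

Step 15
Reactants: 22 (Z)-2-methylbut-2-en-1-ol
Product: 23 ((2R,3S)-2,3-dimethyloxiran-2-yl)methanol
Conditions: Ti(OiPr)4 (cat.), D-(−)-diethyl tartrate, t-BuOOH, 4 Å MS, CH2Cl2, −20 °C
Reagents that add atoms: tert-butyl hydroperoxide CC(C)(C)OO
Why: In the Sharpless asymmetric epoxidation, syn oxygen transfer keeps CH2OH and the C3 methyl cis, and the D-(−)-tartrate ligand selects the alkene face that gives the (2R,3S) epoxy alcohol.

Step 16
Reactants: 23 ((2R,3S)-2,3-dimethyloxiran-2-yl)methanol
Product: 24 (2S,3S)-2,3-dimethyloxirane-2-carboxylic acid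
Conditions: TEMPO (cat.), PhI(OAc)2, MeCN/H2O, rt
Reagents that add atoms: water O
Why: Oxoammonium oxidation takes the primary alcohol through the aldehyde hydrate to the acid under nearly neutral conditions that leave the epoxide and both stereocentres intact (the C2 descriptor changes only because the priorities change).

Step 17
Reactants: 24 (2S,3S)-2,3-dimethyloxirane-2-carboxylic acid; 20 (1S,2R,4aR,7R,8aS)-2-hydroxy-7-isopropyl-1,4a-dimethyl-6-oxodecahydronaphthalen-1-yl acetate
Product: 26 CNP0221066.1, via mixed anhydride 25 (not isolated)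
Conditions: 2,4,6-Cl3C6H2COCl, Et3N, toluene, rt; then 20, DMAP, 0 °C to rt
Reagents that add atoms: none
Why: In the Yamaguchi esterification DMAP attacks the aliphatic carbonyl of the preformed mixed anhydride, the acylpyridinium ion acylates the only free hydroxyl (equatorial O3) with retention everywhere, and any minor acid enantiomer is removed as a diastereomeric ester.

Compound list
1 | (R)-3-hydroxydihydrofuran-2(3H)-one | O=C1OCC[C@H]1O | starting material
2 | (R)-3-(benzyloxy)dihydrofuran-2(3H)-one | O=C1OCC[C@H]1OCc1ccccc1 | intermediate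
3 | (R)-2-(benzyloxy)-4-hydroxy-N-methoxy-N-methylbutanamide | CON(C)C(=O)[C@H](OCc1ccccc1)CCO | intermediate
4 | (R)-2-(benzyloxy)-4-iodo-N-methoxy-N-methylbutanamide | CON(C)C(=O)[C@H](OCc1ccccc1)CCI | intermediate
5 | 3-methylbutanal | CC(C)CC=O | starting material
6 | (±)-6-methylhept-2-yn-4-ol | CC#CC(O)CC(C)C | intermediate
7 | (E)-alkenylzirconocene chloride from 6, O-zirconated | Cl[Zr](C1C=CC=C1)(C1C=CC=C1)/C(C)=C/C(CC(C)C)O[Zr](Cl)(C1C=CC=C1)C1C=CC=C1 | intermediate
8 | (±)-(E)-2-iodo-6-methylhept-2-en-4-ol | I/C(C)=C/C(O)CC(C)C | intermediate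
9 | (E)-2-iodo-6-methylhept-2-en-4-one | I/C(C)=C/C(=O)CC(C)C | intermediate
10 | (R)-[3-(benzyloxy)-4-(methoxy(methyl)amino)-4-oxobutyl]zinc iodide | CON(C)C(=O)[C@H](OCc1ccccc1)CC[Zn]I | intermediate
11 | (R,E)-2-(benzyloxy)-N-methoxy-N,5,9-trimethyl-7-oxodec-5-enamide | CON(C)C(=O)[C@H](OCc1ccccc1)CC/C(C)=C/C(=O)CC(C)C | intermediate
12 | potassium (5E,7Z)-dienolate of 11 | CON(C)C(=O)[C@H](OCc1ccccc1)CC/C(C)=C/C([O-])=C/C(C)C.[K+] | intermediate
13 | (R,5E,7Z)-2-(benzyloxy)-7-((tert-butyldimethylsilyl)oxy)-N-methoxy-N,5,9-trimethyldeca-5,7-dienamide | CON(C)C(=O)[C@H](OCc1ccccc1)CC/C(C)=C/C(O[Si](C)(C)C(C)(C)C)=C/C(C)C | intermediate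
14 | (R,7E,9Z)-4-(benzyloxy)-9-((tert-butyldimethylsilyl)oxy)-7,11-dimethyldodeca-1,7,9-trien-3-one | C=CC(=O)[C@H](OCc1ccccc1)CC/C(C)=C/C(O[Si](C)(C)C(C)(C)C)=C/C(C)C | intermediate
15 | (2R,4aR,7S,8aS)-2-(benzyloxy)-6-((tert-butyldimethylsilyl)oxy)-7-isopropyl-4a-methyl-3,4,4a,7,8,8a-hexahydronaphthalen-1(2H)-one (cis-fused, 7-epi) | O=C1[C@H](OCc3ccccc3)CC[C@]2(C)C=C(O[Si](C)(C)C(C)(C)C)[C@H](C(C)C)C[C@@H]21 | intermediate
16 | bromomagnesium C4 alkoxide from 15 | Br[Mg]O[C@]1(C)[C@H](OCc3ccccc3)CC[C@]2(C)C=C(O[Si](C)(C)C(C)(C)C)[C@H](C(C)C)C[C@@H]21 | intermediate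
17 | (1S,2R,4aR,7S,8aS)-2-(benzyloxy)-6-((tert-butyldimethylsilyl)oxy)-7-isopropyl-1,4a-dimethyl-1,2,3,4,4a,7,8,8a-octahydronaphthalen-1-yl acetate | CC(=O)O[C@]1(C)[C@H](OCc3ccccc3)CC[C@]2(C)C=C(O[Si](C)(C)C(C)(C)C)[C@H](C(C)C)C[C@@H]21 | intermediate
18 | (1S,2R,4aR,7S,8aS)-2-(benzyloxy)-7-isopropyl-1,4a-dimethyl-6-oxodecahydronaphthalen-1-yl acetate (7-epi ketone) | CC(=O)O[C@]1(C)[C@H](OCc3ccccc3)CC[C@]2(C)CC(=O)[C@H](C(C)C)C[C@@H]21 | intermediate
19 | (1S,2R,4aR,7R,8aS)-2-(benzyloxy)-7-isopropyl-1,4a-dimethyl-6-oxodecahydronaphthalen-1-yl acetate | CC(=O)O[C@]1(C)[C@H](OCc3ccccc3)CC[C@]2(C)CC(=O)[C@@H](C(C)C)C[C@@H]21 | intermediate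
20 | (1S,2R,4aR,7R,8aS)-2-hydroxy-7-isopropyl-1,4a-dimethyl-6-oxodecahydronaphthalen-1-yl acetate | CC(=O)O[C@]1(C)[C@H](O)CC[C@]2(C)CC(=O)[C@@H](C(C)C)C[C@@H]21 | intermediate
21 | angelic acid, (Z)-2-methylbut-2-enoic acid | C/C=C(/C)C(=O)O | starting material
22 | (Z)-2-methylbut-2-en-1-ol | C/C=C(/C)CO | intermediate
23 | ((2R,3S)-2,3-dimethyloxiran-2-yl)methanol | OC[C@@]1(C)O[C@H]1C | intermediate
24 | (2S,3S)-2,3-dimethyloxirane-2-carboxylic acid | OC(=O)[C@@]1(C)O[C@H]1C | intermediate
25 | (2S,3S)-2,3-dimethyloxirane-2-carboxylic 2,4,6-trichlorobenzoic anhydride | O=C(OC(=O)[C@@]1(C)O[C@H]1C)c1c(Cl)cc(Cl)cc1Cl | intermediate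
26 | (1S,2R,4aR,7R,8aS)-1-acetoxy-7-isopropyl-1,4a-dimethyl-6-oxodecahydronaphthalen-2-yl (2S,3S)-2,3-dimethyloxirane-2-carboxylate (CNP0221066.1) | CC(=O)O[C@]1(C)[C@H](OC(=O)[C@@]2(C)O[C@H]2C)CC[C@]2(C)CC(=O)[C@@H](C(C)C)C[C@@H]21 | target

Total step count: 17. Longest linear sequence: 11 steps (1, 2, 3, 7, 8, 9, 10, 11, 12, 13, 17). The iodoenone branch (steps 4–6) and the epoxy acid branch (steps 14–16) run in parallel.

Steps most likely to fail

1. Step 10. Facial or endo/exo selectivity may erode, or the Lewis acid may strip the silyl dienol ether before the rings close.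
 - The fallback sets out from 10 and comes back at 19. It builds ring A first, so that a cyclic dienophile guarantees the cis fusion.
 - Negishi coupling of 10 with 2-bromopropene (PdCl2(dppf)) would give (R)-2-(benzyloxy)-N-methoxy-N,5-dimethylhex-5-enamide F1.
 - CH2=CHMgBr would turn it into (R)-4-(benzyloxy)-7-methylocta-1,7-dien-3-one F2, and ring-closing metathesis with the second-generation Hoveyda–Grubbs catalyst would give (R)-6-(benzyloxy)-3-methylcyclohex-2-en-1-one F3.
 - The diene comes from 4-methylpentan-2-one. Mannich-type α-methylenation (paraformaldehyde, iPr2NH·CF3CO2H) gives 4-methyl-3-methylidenepentan-2-one F4, and kinetic silylation (KN(SiMe3)2, TBSCl) gives 2-(tert-butyldimethylsilyloxy)-3-isopropylbuta-1,3-diene F5.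
 - An intermolecular Diels–Alder reaction of F3 with F5 follows, under the mixed Lewis acid AlBr3/AlMe3 that is known for hindered silyloxydiene/β-methyl enone pairs. It forms C9–C10 and C5–C6 with axial attack at C10, cis to the equatorial benzyloxy group.
 - The product is (2R,4aR,8aS)-2-(benzyloxy)-6-((tert-butyldimethylsilyl)oxy)-7-isopropyl-4a-methyl-3,4,4a,5,8,8a-hexahydronaphthalen-1(2H)-one F6.
 - MeMgBr then Ac2O as in step 11 would give (1S,2R,4aR,8aS)-2-(benzyloxy)-6-((tert-butyldimethylsilyl)oxy)-7-isopropyl-1,4a-dimethyl-1,2,3,4,4a,5,8,8a-octahydronaphthalen-1-yl acetate F7. The conditions of step 12 then lead to 19.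

2. Step 7. The E geometry may be lost through reversible iodide addition to the β-iodoenone, or the zinc reagent may be protonated before it couples.
 - The fallback sets out from 8 and 10 and comes back at 11. It couples at the alcohol oxidation level and oxidises afterwards.
 - 10 is coupled with unprotected 8 under Pd(OAc)2/SPhos, conditions known to tolerate free hydroxyl groups. This gives (2R,5E)-2-(benzyloxy)-7-hydroxy-N-methoxy-N,5,9-trimethyldec-5-enamide F8 as a mixture of carbinol epimers.
 - MnO2 then oxidises it to 11.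

3. Step 17. Acylation of the hindered O3 may be slow enough for base-induced acetyl migration from O4 to O3 to compete.
 - The fallback sets out from 20 and comes back at 26. It reverses the order of the two acylations.
 - K2CO3 in MeOH converges 20 and any migrated isomer on the (3R,4S,5S,7R,10R)-3,4-dihydroxy-cis-eudesman-8-one F9.
 - Mixed anhydride 25 with DMAP acylates only the secondary O3 and gives the (3R,4S,5S,7R,10R)-4-hydroxy-8-oxo-cis-eudesman-3-yl (2S,3S)-2,3-dimethyloxirane-2-carboxylate F10.
 - The tertiary O4 is then acetylated with Ac2O under Sc(OTf)3 catalysis at low temperature to give 26.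

Further compounds
F1 | step 10 | (R)-2-(benzyloxy)-N-methoxy-N,5-dimethylhex-5-enamide | CON(C)C(=O)[C@H](OCc1ccccc1)CCC(C)=C
F2 | step 10 | (R)-4-(benzyloxy)-7-methylocta-1,7-dien-3-one | C=CC(=O)[C@H](OCc1ccccc1)CCC(C)=C
F3 | step 10 | (R)-6-(benzyloxy)-3-methylcyclohex-2-en-1-one | O=C1C=C(C)CC[C@H]1OCc1ccccc1
F4 | step 10 | 4-methyl-3-methylidenepentan-2-one | CC(=O)C(=C)C(C)C
F5 | step 10 | 2-(tert-butyldimethylsilyloxy)-3-isopropylbuta-1,3-diene | C=C(O[Si](C)(C)C(C)(C)C)C(=C)C(C)C
F6 | step 10 | (2R,4aR,8aS)-2-(benzyloxy)-6-((tert-butyldimethylsilyl)oxy)-7-isopropyl-4a-methyl-3,4,4a,5,8,8a-hexahydronaphthalen-1(2H)-one | O=C1[C@H](OCc3ccccc3)CC[C@]2(C)CC(O[Si](C)(C)C(C)(C)C)=C(C(C)C)C[C@@H]21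
F7 | step 10 | (1S,2R,4aR,8aS)-2-(benzyloxy)-6-((tert-butyldimethylsilyl)oxy)-7-isopropyl-1,4a-dimethyl-1,2,3,4,4a,5,8,8a-octahydronaphthalen-1-yl acetate | CC(=O)O[C@]1(C)[C@H](OCc3ccccc3)CC[C@]2(C)CC(O[Si](C)(C)C(C)(C)C)=C(C(C)C)C[C@@H]21
F8 | step 7 | (2R,5E)-2-(benzyloxy)-7-hydroxy-N-methoxy-N,5,9-trimethyldec-5-enamide | CON(C)C(=O)[C@H](OCc1ccccc1)CC/C(C)=C/C(O)CC(C)C
F9 | step 17 | (3R,4S,5S,7R,10R)-3,4-dihydroxy-cis-eudesman-8-one | O[C@]1(C)[C@H](O)CC[C@]2(C)CC(=O)[C@@H](C(C)C)C[C@@H]21
F10 | step 17 | (3R,4S,5S,7R,10R)-4-hydroxy-8-oxo-cis-eudesman-3-yl (2S,3S)-2,3-dimethyloxirane-2-carboxylate | O[C@]1(C)[C@H](OC(=O)[C@@]2(C)O[C@H]2C)CC[C@]2(C)CC(=O)[C@@H](C(C)C)C[C@@H]21
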